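**Plan**

- Numbering runs C1 (alkyne CH) to C15 (ethyl CH3); the ring oxygen joins C9 and C13. Retrosynthesis cuts C10–Cl and C12–Br (each back to the epimeric C–O), then O–C9 (reduction of a C9 oxocarbenium ion), C7–C8 (aldol onto a C1–C7 α-chloroaldehyde), C8–C9 (methyl onto a C9 acyl group), and last C13–C14 together with O–C9 at the lactone level.
- Enabling feature: the C9–C13 segment, oxygenated at C10 and C12 on either side of the C11 methylene, is the carbon ring of trans-cyclopent-4-ene-1,3-diol opened between its two alkene carbons. The C2 axis of its bis-ether lets an ester/aldehyde ozonolysis give one product (C9 ester, C13 aldehyde).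
- Forward: the six-membered ring (O, C9–C13) arises first as a δ-lactone (ethyl Grignard addition, then lactonisation). It is relayed through a Weinreb amide to the open C9 methyl ketone, joined at C7–C8 to fragment C1–C7, and closed again as the oxane by silane reduction. Two halide displacements and desilylation finish the route.
- Stereochemistry: C10 and C12 come from the chiral-pool cyclopentenol (one Mitsunobu inversion; both inverted once more by halide at the end). C13 is set by Cram chelation, C6 by enamine-catalysed chlorination, C7 by 1,2-anti addition to the α-chloroaldehyde, C9 by axial hydride delivery, and C3=C4 by syn-hydrozirconation.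

Key step: step 5

Assumption: (2S,5S)-2,5-diphenylpyrrolidine is taken to deliver the (R)-α-chloroaldehyde 20; should the sense be the reverse, its (2R,5R) antipode is used.

**Route**

Step 1
Reactants: 1 (1R,4S)-cis-4-acetoxycyclopent-2-en-1-ol
Product: 2 (1S,4S)-4-acetoxycyclopent-2-en-1-yl 4-nitrobenzoate (trans diester)
Conditions: 4-nitrobenzoic acid, PPh3, DIAD, THF, 0 °C → rt
Reagents that add atoms: 4-nitrobenzoic acid, O=C(O)c1ccc(cc1)[N+](=O)[O-]
Why: Mitsunobu esterification displaces the activated allylic oxygen by SN2 with inversion, so the cis monoacetate should become the trans (1S,4S) diester, the acidic nitrobenzoate favouring clean inversion.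

Step 2
Reactants: 2 (1S,4S)-4-acetoxycyclopent-2-en-1-yl 4-nitrobenzoate
Product: 3 (1S,3S)-cyclopent-4-ene-1,3-diol
Conditions: K2CO3 (cat.), MeOH, 0 °C → rt
Reagents that add atoms: none
Why: Base-catalysed transesterification (methanolysis) cleaves both esters at the acyl–oxygen bond, so neither carbinol centre is touched and the C2-symmetric trans diol should result.

Step 3
Reactants: 3 (1S,3S)-cyclopent-4-ene-1,3-diol; 4 2-(bromomethyl)naphthalene
Product: 5 (3S,5S)-3,5-bis(naphthalen-2-ylmethoxy)cyclopent-1-ene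
Conditions: NaH, n-Bu4NI (cat.), DMF, 0 °C → rt
Reagents that add atoms: 2-(bromomethyl)naphthalene (4), BrCc1ccc2ccccc2c1
Why: Williamson etherification of both alkoxides; the 2-naphthylmethyl ether is a benzyl-type, chelating ether that should survive the later Lewis acid/silane step and still be removable with DDQ.

Step 4
Reactants: 5 (3S,5S)-3,5-bis(naphthalen-2-ylmethoxy)cyclopent-1-ene
Product: 7 methyl (2S,4S)-2,4-bis(naphthalen-2-ylmethoxy)-5-oxopentanoate, via methoxy hydroperoxide 6 (not isolated)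
Conditions: O3, NaHCO3, CH2Cl2/MeOH, −78 °C (Sudan Red 7B end-point); then Ac2O, Et3N, CH2Cl2, 0 °C → rt
Reagents that add atoms: ozone, [O-][O+]=O; methanol, CO
Why: Criegee ozonolysis in methanol traps the carbonyl oxide as the α-methoxy hydroperoxide 6 beside the aldehyde, and acylation–elimination turns that terminus into the methyl ester; the C2 axis makes either direction of cleavage give the same C9 ester/C13 aldehyde, and the strained alkene should be consumed well before the naphthalene rings.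

Step 5
Reactants: 7 methyl (2S,4S)-2,4-bis(naphthalen-2-ylmethoxy)-5-oxopentanoate; 8 ethylmagnesium bromide
Product: 10 (3S,5S,6S)-6-ethyl-3,5-bis(naphthalen-2-ylmethoxy)oxan-2-one, via bromomagnesium alkoxide 9 (not isolated)
Conditions: MgBr2·OEt2, CH2Cl2, −78 °C; EtMgBr (1.1 equiv, Et2O), −78 → 0 °C; aq NH4Cl
Reagents that add atoms: ethylmagnesium bromide (8), CC[Mg]Br
Why: Magnesium bridges the C13 aldehyde oxygen and the C12 ether oxygen in a five-membered Cram chelate, and ethyl adds to the face away from the C11 chain, forming C13–C14 and the 12,13-syn alkoxide 9. The closest known reaction type is the chelation-controlled Grignard addition to an α-alkoxy aldehyde. On warming, the C13 alkoxide attacks the C9 methyl ester and expels methoxide, a 6-exo-trig acyl substitution that closes the δ-lactone ring (O, C9–C13). The new C13 stereocentre is controlled by the C12 stereocentre through the chelate, while C10 and C12 pass through unchanged. The step needs chelate control over Felkin–Anh addition and aldehyde over ester addition. The benzyl-type ether at C12, MgBr2 in non-coordinating CH2Cl2 and one equivalent of reagent at −78 °C should secure both.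

Step 6
Reactants: 10 (3S,5S,6S)-6-ethyl-3,5-bis(naphthalen-2-ylmethoxy)oxan-2-one
Product: 11 (2S,4S,5S)-5-hydroxy-N-methoxy-N-methyl-2,4-bis(naphthalen-2-ylmethoxy)heptanamide
Conditions: MeNH(OMe)·HCl, AlMe3, CH2Cl2, 0 °C → rt
Reagents that add atoms: N,O-dimethylhydroxylamine hydrochloride, CNOC.Cl
Why: Weinreb aminolysis of the lactone by the aluminium amide (acyl substitution at C9) frees the C13 hydroxyl and leaves an acyl donor that accepts exactly one carbon nucleophile, with no stereocentre involved.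

Step 7
Reactants: 11 (2S,4S,5S)-5-hydroxy-N-methoxy-N-methyl-2,4-bis(naphthalen-2-ylmethoxy)heptanamide
Product: 12 (2S,4S,5S)-N-methoxy-N-methyl-2,4-bis(naphthalen-2-ylmethoxy)-5-(triethylsilyloxy)heptanamide
Conditions: Et3SiCl, imidazole, DMF, 0 °C → rt
Reagents that add atoms: chlorotriethylsilane, CC[Si](Cl)(CC)CC
Why: O-silylation of the secondary alcohol blocks relactonisation and hemiketal formation, and the triethylsilyl ether is labile enough to be lost in the flask during the later reductive ring closure.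

Step 8
Reactants: 12 (2S,4S,5S)-N-methoxy-N-methyl-2,4-bis(naphthalen-2-ylmethoxy)-5-(triethylsilyloxy)heptanamide
Product: 13 (3S,5S,6S)-3,5-bis(naphthalen-2-ylmethoxy)-6-(triethylsilyloxy)octan-2-one
Conditions: MeMgBr, THF, 0 °C
Reagents that add atoms: methylmagnesium bromide, C[Mg]Br
Why: Weinreb ketone synthesis: the chelated tetrahedral adduct holds until work-up, so a single methyl (C8) should add at C9 without epimerising C10.

Step 9
Reactants: 14 pent-4-yn-1-ol
Product: 16 (E)-5-iodopent-4-en-1-ol, via alkenylzirconocene 15 (not isolated)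
Conditions: Cp2Zr(H)Cl (2.2 equiv), THF, rt; then I2, 0 °C
Reagents that add atoms: iodine, II
Why: Hydrozirconation (after the first equivalent has capped the hydroxyl) adds Zr–H syn across the terminal alkyne with zirconium on the end carbon, and iodinolysis with retention should give only the E vinyl iodide that becomes C3=C4.

Step 10
Reactants: 16 (E)-5-iodopent-4-en-1-ol; 17 ethynyltrimethylsilane
Product: 18 (E)-7-(trimethylsilyl)hept-4-en-6-yn-1-ol
Conditions: PdCl2(PPh3)2 (cat.), CuI (cat.), Et3N, THF, rt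
Reagents that add atoms: ethynyltrimethylsilane (17), C#C[Si](C)(C)C
Why: Sonogashira coupling of a vinyl iodide proceeds with retention of alkene geometry and tolerates the free alcohol, giving the silyl-capped E enyne (C1–C4).

Step 11
Reactants: 18 (E)-7-(trimethylsilyl)hept-4-en-6-yn-1-ol
Product: 19 (E)-7-(trimethylsilyl)hept-4-en-6-ynal
Conditions: Dess–Martin periodinane, NaHCO3, CH2Cl2, 0 °C → rt
Reagents that add atoms: none
Why: Dess–Martin oxidation of the primary alcohol is neutral and should not move the skipped enyne into conjugation.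

Step 12
Reactants: 19 (E)-7-(trimethylsilyl)hept-4-en-6-ynal
Product: 20 (2R,4E)-2-chloro-7-(trimethylsilyl)hept-4-en-6-ynal
Conditions: N-chlorosuccinimide, (2S,5S)-2,5-diphenylpyrrolidine (10 mol %), CH2Cl2, 0 °C; used at once without chromatography
Reagents that add atoms: N-chlorosuccinimide, O=C1CCC(=O)N1Cl
Why: Enamine-catalysed α-chlorination: the C2-symmetric pyrrolidine shields one face of the enamine so that chlorine is delivered to one face and C6 is set, and immediate use limits epimerisation of the labile α-chloroaldehyde.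

Step 13
Reactants: 13 (3S,5S,6S)-3,5-bis(naphthalen-2-ylmethoxy)-6-(triethylsilyloxy)octan-2-one; 20 (2R,4E)-2-chloro-7-(trimethylsilyl)hept-4-en-6-ynal
Product: 22 (3S,4S,6S,9S,10R,12E)-10-chloro-9-hydroxy-4,6-bis(naphthalen-2-ylmethoxy)-3-(triethylsilyloxy)-15-(trimethylsilyl)pentadec-12-en-14-yn-7-one, via lithium enolate 21 (not isolated)
Conditions: LiN(i-Pr)2, THF, −78 °C; then 20, −78 °C; NH4Cl quench at −78 °C
Reagents that add atoms: none
Why: Lithium aldol addition: kinetic deprotonation at the C8 methyl gives enolate 21, which adds to the α-chloroaldehyde with C–Cl antiperiplanar to the carbonyl (Cornforth/polar Felkin–Anh control), so the 6,7-anti chlorohydrin (C7 S from C6 R) should form together with the C7–C8 bond.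

Step 14
Reactants: 22 (the β-hydroxy ketone of step 13)
Product: 23 (3S,4S,6S,9S,10R,12E)-10-chloro-4,6-bis(naphthalen-2-ylmethoxy)-7-oxo-3-(triethylsilyloxy)-15-(trimethylsilyl)pentadec-12-en-14-yn-9-yl acetate
Conditions: Ac2O, pyridine, DMAP (cat.), CH2Cl2, 0 °C
Reagents that add atoms: acetic anhydride, CC(=O)OC(C)=O
Why: O-acylation installs the C7 acetate of the target and at the same time blocks retro-aldol cleavage and epoxide formation from the chlorohydrin.

Step 15
Reactants: 23 (the acetoxy ketone of step 14)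
Product: 25 (2S,3R,5E)-3-chloro-1-[(2R,3S,5S,6S)-6-ethyl-3,5-bis(naphthalen-2-ylmethoxy)oxan-2-yl]-8-(trimethylsilyl)oct-5-en-7-yn-2-yl acetate, via oxocarbenium triflate 24 (not isolated)
Conditions: Et3SiH, Me3SiOTf, CH2Cl2, −78 → −20 °C
Reagents that add atoms: none
Why: Reductive etherification: the silyl triflate activates the C9 ketone, the C13 silyl ether oxygen closes onto it (6-exo-trig) to give the cyclic oxocarbenium ion 24, and axial hydride delivery to the half-chair with the C13 ethyl and C10 ether pseudo-equatorial and the C12 ether pseudo-axial should set C9–H cis to C13–H (2,6-cis oxane).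

Step 16
Reactants: 25 (the bis-ether oxane of step 15)
Product: 26 (2S,3R,5E)-3-chloro-1-[(2R,3S,5S,6S)-6-ethyl-3,5-dihydroxyoxan-2-yl]-8-(trimethylsilyl)oct-5-en-7-yn-2-yl acetate
Conditions: DDQ, CH2Cl2/pH 7 buffer, rt
Reagents that add atoms: none
Why: Oxidative cleavage of the 2-naphthylmethyl ethers (benzylic hydride abstraction, then hydrolysis of the hemiacetal) leaves the acetate, the chloride and the silyl enyne untouched and frees the equatorial C10 and axial C12 hydroxyls.

Step 17
Reactants: 26 (the diol of step 16)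
Product: 27 (2S,3R,5E)-1-[(2R,3S,5S,6S)-3,5-bis(chloromethanesulfonyloxy)-6-ethyloxan-2-yl]-3-chloro-8-(trimethylsilyl)oct-5-en-7-yn-2-yl acetate
Conditions: ClCH2SO2Cl, pyridine, CH2Cl2, 0 °C
Reagents that add atoms: chloromethanesulfonyl chloride, ClCS(Cl)(=O)=O
Why: O-sulfonylation of both hydroxyls with a small, strongly nucleofugal group retains both configurations and removes any need to tell the two hydroxyls apart at this stage.

Step 18
Reactants: 27 (the bis-sulfonate of step 17)
Product: 28 (2S,3R,5E)-1-[(2R,3S,5R,6S)-5-bromo-3-(chloromethanesulfonyloxy)-6-ethyloxan-2-yl]-3-chloro-8-(trimethylsilyl)oct-5-en-7-yn-2-yl acetate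
Conditions: n-Bu4NBr (1.1 equiv), toluene, rt → 40 °C
Reagents that add atoms: tetrabutylammonium bromide, CCCC[N+](CCCC)(CCCC)CCCC.[Br-]
Why: SN2 displacement with inversion at C12: the axial sulfonate is open to attack from the equatorial side, whereas attack at the equatorial C10 sulfonate would have to come in axially, syn to the axial C12 group, so bromide should enter only at C12 and end up equatorial.

Step 19
Reactants: 28 (the bromo sulfonate of step 18)
Product: 29 (2S,3R,5E)-1-[(2R,3R,5R,6S)-5-bromo-3-chloro-6-ethyloxan-2-yl]-3-chloro-8-(trimethylsilyl)oct-5-en-7-yn-2-yl acetate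
Conditions: LiCl, DMF, 50 °C
Reagents that add atoms: lithium chloride, [Li+].[Cl-]
Why: SN2 displacement with inversion at C10: with C12 now carrying an equatorial bromide the axial approach to C10 meets only hydrogen, and the chloromethanesulfonate leaves far faster than the secondary bromide, so the axial C10 chloride should form while C12–Br persists.

Step 20
Reactants: 29 (the silyl enyne of step 19)
Product: 30 (2S,3R,5E)-1-[(2R,3R,5R,6S)-5-bromo-3-chloro-6-ethyloxan-2-yl]-3-chlorooct-5-en-7-yn-2-yl acetate (target)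
Conditions: n-Bu4NF, AcOH, THF, −20 → 0 °C
Reagents that add atoms: none
Why: Fluoride-induced protodesilylation of the alkynylsilane is fast at low temperature, and the acetic acid buffer should keep the acetate and the three secondary halides intact.

**Compound list**

1 | (1R,4S)-cis-4-acetoxycyclopent-2-en-1-ol | CC(=O)O[C@@H]1C=C[C@H](O)C1 | starting material
2 | (1S,4S)-4-acetoxycyclopent-2-en-1-yl 4-nitrobenzoate | CC(=O)O[C@@H]1C=C[C@@H](OC(=O)c2ccc(cc2)[N+](=O)[O-])C1 | intermediate
3 | (1S,3S)-cyclopent-4-ene-1,3-diol | O[C@@H]1C=C[C@@H](O)C1 | intermediate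
4 | 2-(bromomethyl)naphthalene | BrCc1ccc2ccccc2c1 | starting material
5 | (3S,5S)-3,5-bis(naphthalen-2-ylmethoxy)cyclopent-1-ene | C(O[C@@H]1C=C[C@@H](OCc2ccc3ccccc3c2)C1)c1ccc2ccccc2c1 | intermediate
6 | (2S,4S)-5-hydroperoxy-5-methoxy-2,4-bis(naphthalen-2-ylmethoxy)pentanal (C5 epimers) | COC(OO)[C@@H](OCc1ccc2ccccc2c1)C[C@H](OCc1ccc2ccccc2c1)C=O | intermediate (not isolated)
7 | methyl (2S,4S)-2,4-bis(naphthalen-2-ylmethoxy)-5-oxopentanoate | COC(=O)[C@@H](OCc1ccc2ccccc2c1)C[C@H](OCc1ccc2ccccc2c1)C=O | intermediate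
8 | ethylmagnesium bromide | CC[Mg]Br | starting material
9 | bromomagnesium (3S,4S,6S)-7-methoxy-4,6-bis(naphthalen-2-ylmethoxy)-7-oxoheptan-3-olate | CC[C@H](O[Mg]Br)[C@@H](OCc1ccc2ccccc2c1)C[C@H](OCc1ccc2ccccc2c1)C(=O)OC | intermediate (not isolated)
10 | (3S,5S,6S)-6-ethyl-3,5-bis(naphthalen-2-ylmethoxy)oxan-2-one | CC[C@@H]1OC(=O)[C@@H](OCc2ccc3ccccc3c2)C[C@@H]1OCc1ccc2ccccc2c1 | intermediate
11 | (2S,4S,5S)-5-hydroxy-N-methoxy-N-methyl-2,4-bis(naphthalen-2-ylmethoxy)heptanamide | CC[C@H](O)[C@@H](OCc1ccc2ccccc2c1)C[C@H](OCc1ccc2ccccc2c1)C(=O)N(C)OC | intermediate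
12 | (2S,4S,5S)-N-methoxy-N-methyl-2,4-bis(naphthalen-2-ylmethoxy)-5-(triethylsilyloxy)heptanamide | CC[C@H](O[Si](CC)(CC)CC)[C@@H](OCc1ccc2ccccc2c1)C[C@H](OCc1ccc2ccccc2c1)C(=O)N(C)OC | intermediate
13 | (3S,5S,6S)-3,5-bis(naphthalen-2-ylmethoxy)-6-(triethylsilyloxy)octan-2-one | CC[C@H](O[Si](CC)(CC)CC)[C@@H](OCc1ccc2ccccc2c1)C[C@H](OCc1ccc2ccccc2c1)C(C)=O | intermediate
14 | pent-4-yn-1-ol | C#CCCCO | starting material
15 | (E)-alkenylzirconocene chloride from 14, oxygen also zirconated | Cl[Zr](/C=C/CCCO[Zr](Cl)(C1C=CC=C1)C1C=CC=C1)(C1C=CC=C1)C1C=CC=C1 | intermediate (not isolated)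
16 | (E)-5-iodopent-4-en-1-ol | OCCC/C=C/I | intermediate
17 | ethynyltrimethylsilane | C#C[Si](C)(C)C | starting material
18 | (E)-7-(trimethylsilyl)hept-4-en-6-yn-1-ol | C[Si](C)(C)C#C/C=C/CCCO | intermediate
19 | (E)-7-(trimethylsilyl)hept-4-en-6-ynal | C[Si](C)(C)C#C/C=C/CCC=O | intermediate
20 | (2R,4E)-2-chloro-7-(trimethylsilyl)hept-4-en-6-ynal | C[Si](C)(C)C#C/C=C/C[C@@H](Cl)C=O | intermediate
21 | lithium enolate of 13 (C8=C9, O–Li) | [Li]OC(=C)[C@@H](OCc1ccc2ccccc2c1)C[C@H](OCc1ccc2ccccc2c1)[C@H](CC)O[Si](CC)(CC)CC | intermediate (not isolated)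
22 | (3S,4S,6S,9S,10R,12E)-10-chloro-9-hydroxy-4,6-bis(naphthalen-2-ylmethoxy)-3-(triethylsilyloxy)-15-(trimethylsilyl)pentadec-12-en-14-yn-7-one | C[Si](C)(C)C#C/C=C/C[C@@H](Cl)[C@@H](O)CC(=O)[C@@H](OCc1ccc2ccccc2c1)C[C@H](OCc1ccc2ccccc2c1)[C@H](CC)O[Si](CC)(CC)CC | intermediate
23 | (3S,4S,6S,9S,10R,12E)-10-chloro-4,6-bis(naphthalen-2-ylmethoxy)-7-oxo-3-(triethylsilyloxy)-15-(trimethylsilyl)pentadec-12-en-14-yn-9-yl acetate | C[Si](C)(C)C#C/C=C/C[C@@H](Cl)[C@@H](OC(C)=O)CC(=O)[C@@H](OCc1ccc2ccccc2c1)C[C@H](OCc1ccc2ccccc2c1)[C@H](CC)O[Si](CC)(CC)CC | intermediate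
24 | cyclic C9 oxocarbenium triflate (O1=C9, substituents as in 25) | C[Si](C)(C)C#C/C=C/C[C@@H](Cl)[C@H](CC1=[O+][C@@H](CC)[C@@H](OCc2ccc3ccccc3c2)C[C@@H]1OCc1ccc2ccccc2c1)OC(C)=O.[O-]S(=O)(=O)C(F)(F)F | intermediate (not isolated)
25 | (2S,3R,5E)-3-chloro-1-[(2R,3S,5S,6S)-6-ethyl-3,5-bis(naphthalen-2-ylmethoxy)oxan-2-yl]-8-(trimethylsilyl)oct-5-en-7-yn-2-yl acetate | C[Si](C)(C)C#C/C=C/C[C@@H](Cl)[C@H](C[C@H]1O[C@@H](CC)[C@@H](OCc2ccc3ccccc3c2)C[C@@H]1OCc1ccc2ccccc2c1)OC(C)=O | intermediate
26 | (2S,3R,5E)-3-chloro-1-[(2R,3S,5S,6S)-6-ethyl-3,5-dihydroxyoxan-2-yl]-8-(trimethylsilyl)oct-5-en-7-yn-2-yl acetate | C[Si](C)(C)C#C/C=C/C[C@@H](Cl)[C@H](C[C@H]1O[C@@H](CC)[C@@H](O)C[C@@H]1O)OC(C)=O | intermediate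
27 | (2S,3R,5E)-1-[(2R,3S,5S,6S)-3,5-bis(chloromethanesulfonyloxy)-6-ethyloxan-2-yl]-3-chloro-8-(trimethylsilyl)oct-5-en-7-yn-2-yl acetate | C[Si](C)(C)C#C/C=C/C[C@@H](Cl)[C@H](C[C@H]1O[C@@H](CC)[C@@H](OS(=O)(=O)CCl)C[C@@H]1OS(=O)(=O)CCl)OC(C)=O | intermediate
28 | (2S,3R,5E)-1-[(2R,3S,5R,6S)-5-bromo-3-(chloromethanesulfonyloxy)-6-ethyloxan-2-yl]-3-chloro-8-(trimethylsilyl)oct-5-en-7-yn-2-yl acetate | C[Si](C)(C)C#C/C=C/C[C@@H](Cl)[C@H](C[C@H]1O[C@@H](CC)[C@H](Br)C[C@@H]1OS(=O)(=O)CCl)OC(C)=O | intermediate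
29 | (2S,3R,5E)-1-[(2R,3R,5R,6S)-5-bromo-3-chloro-6-ethyloxan-2-yl]-3-chloro-8-(trimethylsilyl)oct-5-en-7-yn-2-yl acetate | C[Si](C)(C)C#C/C=C/C[C@@H](Cl)[C@H](C[C@H]1O[C@@H](CC)[C@H](Br)C[C@H]1Cl)OC(C)=O | intermediate
30 | (2S,3R,5E)-1-[(2R,3R,5R,6S)-5-bromo-3-chloro-6-ethyloxan-2-yl]-3-chlorooct-5-en-7-yn-2-yl acetate | C#C/C=C/C[C@@H](Cl)[C@H](C[C@H]1O[C@@H](CC)[C@H](Br)C[C@H]1Cl)OC(C)=O | target

**Step count and risks**

Total step count: 20. Longest linear sequence: 16 steps (steps 1–8 and 13–20, from compound 1); the C1–C7 fragment takes steps 9–12.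

The three steps most likely to fail:

Step 15 (reductive ring closure). The β-acetoxy ketone may lose acetic acid across C7–C8 before or after ionisation at C9. Hydride may also arrive on a half-chair that has not settled, eroding the 2,6-cis preference, and the naphthylmethyl ethers could be reduced off by the silyl triflate/silane pair. The fallback closes the ring before the acetate is present and separates ketalisation from reduction. It sets out from compound 22. Treatment with HF·pyridine in THF removes the triethylsilyl group and should give the cyclic hemiketal (3S,5S,6S)-2-[(2S,3R,5E)-3-chloro-2-hydroxy-8-(trimethylsilyl)oct-5-en-7-yn-1-yl]-6-ethyl-3,5-bis(naphthalen-2-ylmethoxy)oxan-2-ol F1. Ionic reduction of its anomeric hydroxyl with Et3SiH and BF3·OEt2 in CH2Cl2/MeCN at −40 °C should then give (2S,3R,5E)-3-chloro-1-[(2R,3S,5S,6S)-6-ethyl-3,5-bis(naphthalen-2-ylmethoxy)oxan-2-yl]-8-(trimethylsilyl)oct-5-en-7-yn-2-ol F2. Acetylation (Ac2O, pyridine) returns to the route at compound 25.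

Step 18 (site-selective bromide displacement). Bromide may fail to discriminate between the axial C12 and the equatorial C10 sulfonate, or may act as a base and cause E2 loss of the axial sulfonate toward C11 or C13. The fallback replaces kinetic discrimination in the displacement by a protecting-group relay. It sets out from diol 26. Silylation with t-BuMe2SiCl and imidazole should select the equatorial C10 hydroxyl and give (2S,3R,5E)-1-[(2R,3S,5S,6S)-3-(tert-butyldimethylsilyloxy)-6-ethyl-5-hydroxyoxan-2-yl]-3-chloro-8-(trimethylsilyl)oct-5-en-7-yn-2-yl acetate F3. The axial C12 hydroxyl is then brominated with inversion through its alkoxyphosphonium salt (CBr4, P(n-Oct)3, toluene, 70 °C) to give (2S,3R,5E)-1-[(2R,3S,5R,6S)-5-bromo-3-(tert-butyldimethylsilyloxy)-6-ethyloxan-2-yl]-3-chloro-8-(trimethylsilyl)oct-5-en-7-yn-2-yl acetate F4. HF·pyridine frees (2S,3R,5E)-1-[(2R,3S,5R,6S)-5-bromo-6-ethyl-3-hydroxyoxan-2-yl]-3-chloro-8-(trimethylsilyl)oct-5-en-7-yn-2-yl acetate F5, and chloromethanesulfonylation (ClCH2SO2Cl, pyridine) returns to the route at compound 28.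

Step 13 (aldol with the α-chloroaldehyde). Under the basic enolate the aldehyde 20 may epimerise at C6 or lose HCl toward the conjugated dienyne, and the addition may show poor facial selectivity or revert by retro-aldol.

**Further compounds**

F1 | step 15 | (3S,5S,6S)-2-[(2S,3R,5E)-3-chloro-2-hydroxy-8-(trimethylsilyl)oct-5-en-7-yn-1-yl]-6-ethyl-3,5-bis(naphthalen-2-ylmethoxy)oxan-2-ol | C[Si](C)(C)C#C/C=C/C[C@@H](Cl)[C@@H](O)CC1(O)O[C@@H](CC)[C@@H](OCc2ccc3ccccc3c2)C[C@@H]1OCc1ccc2ccccc2c1
F2 | step 15 | (2S,3R,5E)-3-chloro-1-[(2R,3S,5S,6S)-6-ethyl-3,5-bis(naphthalen-2-ylmethoxy)oxan-2-yl]-8-(trimethylsilyl)oct-5-en-7-yn-2-ol | C[Si](C)(C)C#C/C=C/C[C@@H](Cl)[C@@H](O)C[C@H]1O[C@@H](CC)[C@@H](OCc2ccc3ccccc3c2)C[C@@H]1OCc1ccc2ccccc2c1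
F3 | step 18 | (2S,3R,5E)-1-[(2R,3S,5S,6S)-3-(tert-butyldimethylsilyloxy)-6-ethyl-5-hydroxyoxan-2-yl]-3-chloro-8-(trimethylsilyl)oct-5-en-7-yn-2-yl acetate | C[Si](C)(C)C#C/C=C/C[C@@H](Cl)[C@H](C[C@H]1O[C@@H](CC)[C@@H](O)C[C@@H]1O[Si](C)(C)C(C)(C)C)OC(C)=O
F4 | step 18 | (2S,3R,5E)-1-[(2R,3S,5R,6S)-5-bromo-3-(tert-butyldimethylsilyloxy)-6-ethyloxan-2-yl]-3-chloro-8-(trimethylsilyl)oct-5-en-7-yn-2-yl acetate | C[Si](C)(C)C#C/C=C/C[C@@H](Cl)[C@H](C[C@H]1O[C@@H](CC)[C@H](Br)C[C@@H]1O[Si](C)(C)C(C)(C)C)OC(C)=O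
F5 | step 18 | (2S,3R,5E)-1-[(2R,3S,5R,6S)-5-bromo-6-ethyl-3-hydroxyoxan-2-yl]-3-chloro-8-(trimethylsilyl)oct-5-en-7-yn-2-yl acetate | C[Si](C)(C)C#C/C=C/C[C@@H](Cl)[C@H](C[C@H]1O[C@@H](CC)[C@H](Br)C[C@@H]1O)OC(C)=O
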